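The flask asked about repeats the green run, and what catches the eye in that run is a leftover.

all flasks: D 0.10 M (fed, over 80 s)
- green: J 0.11 M; the very flask that is asked about, followed so far; the fed solution adds 1.0 times the starting volume
- grey: J 0.17 M; run made earlier; the fed solution adds 1.0 times the starting volume
- flask: J 0.110 M; the fed solution adds 1.0 times the starting volume; time 40 min

| run | time / min | Z / % | D / % |
|---|---|---|---|
| green | 0.333 | 3.7 | 5.7 |
| green | 0.833 | 10.8 | 18.6 |
| green | 1.50 | 13.2 | 46.2 |
| green | 4.00 | 11.7 | 43.1 |
| green | 8.00 | 10.8 | 38.9 |
| grey | 0.417 | 9.9 | 4.6 |
| grey | 1.33 | 22.7 | 32.8 |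
| grey | 4.00 | 22.5 | 25.4 |
| grey | 12.0 | 20.3 | 16.8 |
| grey | 40.0 | 13.0 | 6.5 |

(standard deviation of a reading: 0.5 percentage points)

- every charge counts on the volume at the start, and the solution that is fed holds the whole dose
- what may be going on: D + J -> G; J + G -> L; J + L -> Z; J <-> Q; Z -> X
- percentages count the whole charge, also what has not yet gone in

* time up to 40 min at which Z stands highest
* the amount of Z, in percent of the D charged, at that time
* earliest time at which at least nineteen twentieths of that best amount are there, in min
* latest time at which they still are, in min

At 1.50 min, with the feed over, the green flask still holds 46.2% of its D, although its J was charged at 110% of the D charge, more than D. Both numbers stand, and we clear them up by counting J. Each Z holds 3 J and each G holds one, so the green readings at that time account for 80.2% of the D charge in J, with L left aside because it was not read. That leaves 30 percentage points of J outside these products. D then falls by 3.1 points in 2.50 min, so we suppose that this J waits mostly as Q.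

J is the limiting reagent for Z, because 3 J for each D asks for more than the J charge holds. Its ceiling is the J charge over 3 times the D charge, 36.7% of the D charge in green. We call the highest Z reading divided by that ceiling the J share 36.0%, a ratio with no clock in it. The grey run, with a ceiling of 56.7%, reads 40.1%. For this flask, our share simply returns the green reading of 13.2%, give or take 0.5 points.

The forecast puts the peak at 1.45 min (1.3 min to 1.9 min) with 12.9% (12.3% to 13.6%). It sets the window from 1.05 min (0.95 min to 1.2 min) to 3.2 min (2.2 min to 5 min), holding that “Z only declines afterwards”.

The flask peaks at 12.3% at 1.44 min, and its window runs from 0.959 min to 4.22 min, later than the forecast's close.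

    D + J → G (k = 3.49 /M/s)
    J + G → L (k = 0.471 /M/s)
    J + L → Z (k = 10.6 /M/s)
    J ⇌ Q (K = 10.0, k = 0.0101 /s)
    Z → X (k = 4.99 × 10⁻⁴ /s)

The most Z that the charges allow in this flask by the steps listed, no other path taking anything, is 36.7%, so its J share is 33.5%. A neighbouring flask is the same flask with D at 0.060 M. Its ceiling is 61.1%, and our share gives 22.0% there, while that flask reached 20.3%.

(The data are simulated from invented constants; the scatter is artificial.)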